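The earlier runs and the new flask were computed from invented constants, and the scatter is random.

Two excesses and one comparison between them are asked.

the same everywhere: left-handed substrate 0.21 M; right-handed substrate 0.21 M; added ligand 0.58 mM

| charge | partner | protic impurity | catalyst | remark | time |
|---|---|---|---|---|---|
| eta | 0.21 M | 4.2 mM | 0.055 mM | run made earlier |  |
| delta | 0.21 M | 4.2 mM | 0.18 mM | run made earlier |  |
| Monday's | 0.210 M | 4.20 mM | 0.21 mM |  | 15 h |
| Tuesday's | 0.210 M | 4.20 mM | 0.080 mM |  | 15 h |

- eta (time / h: left-handed product / %, right-handed product / %): 0.417: 3.7, 0; 1.00: 6.5, 0; 2.00: 8.2, 0.1; 3.00: 9.3, 0.2; 5.00: 10.7, 0.4; 6.00: 10.9, 0.2; 8.00: 11.0, 0.7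
- delta (time / h: left-handed product / %, right-handed product / %): 0.417: 9.5, 0.3; 1.00: 15.2, 0.8; 2.00: 19.9, 0.4; 3.00: 21.8, 0.9; 5.00: 22.9, 0.8; 6.00: 23.5, 0.3; 8.00: 24.9, 0.3

(readings scatter by 0.3 percentage points)

- catalyst is single-handed; left-handed substrate and right-handed substrate are mirror images of each other, charged as a racemate, each of them at the stated concentration
- what may be going on: partner + catalyst + left-handed substrate -> catalyst + left-handed product; partner + catalyst + right-handed substrate -> catalyst + right-handed product; catalyst + added ligand <-> idle complex; catalyst <-> dormant form; partner + protic impurity -> quenched reagent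
- an excess is below zero if the other one leads

1. which of the two ends with the higher excess of left-handed product over right-handed product in the product ("neither" if they lie within 2 percentage points) (Monday's / Tuesday's / neither)
2. excess of left-handed product over right-handed product in the product at the end, Monday's
3. excess of left-handed product over right-handed product in the product at the end, Tuesday's

Let r and q be the fractions of left-handed and right-handed substrate still left. Both substrates meet the same catalyst and partner, so those two factors cancel from the ratio of the two rates, and integration gives ln r = s ln q. The product excess is then (q − r)/(2 − q − r). Over the last 5 readings of each run, r averages 54.8 % in delta and 80.0 % in eta. The right-handed product averages 0.430 %, a mean good to about 0.095 percentage points. These readings give s = 48.0, the selectivity factor, the rate constant of the left-handed substrate over that of the right-handed one.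

The bench rule takes the excess as (s − 1)/(s + 1), here 95.9 % for both flasks. It ignores depletion: the closed form lowers the excess by about 2(B − 1)/s, where B = −ln r/(1 − r). The rule therefore misses by the margin of 2 points once B passes 1 + s/100, a border at 1.48.

Partner and left-handed substrate start at a ratio of 1.00, and the impurity claims 2.00 % of the partner, so the two fall nearly together. Then u = (1 − r)/r should grow in proportion to catalyst: at the last readings, delta over eta gives 3.52 in u against 3.27 in catalyst. Continuing delta's last rise in u to 15 h and scaling by catalyst, my reckoning gives r = 39.1 % for Monday's and 62.8 % for Tuesday's. So B is 1.54 in Monday's, past the border, and 1.25 in Tuesday's, inside it. The closed form gives 93.8 % for Monday's and 94.9 % for Tuesday's, estimates that lie 1.1 points apart, less than the margin.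

The forecast reads neither, with 94 % (91.5 % to 96 %) for Monday's and 95 % (92.5 % to 97 %) for Tuesday's, since “The higher conversion costs only slightly”.

Monday's ends at 93.2 % and Tuesday's at 94.3 %, so the answer is neither.

    partner + catalyst + left-handed substrate → catalyst + left-handed product (k = 18000 M⁻² h⁻¹)
    partner + catalyst + right-handed substrate → catalyst + right-handed product (k = 430 M⁻² h⁻¹)
    catalyst + added ligand ⇌ idle complex (K = 780 M⁻¹, k = 280 M⁻¹ h⁻¹)
    catalyst ⇌ dormant form (K = 27.0, k = 0.720 h⁻¹)
    partner + protic impurity → quenched reagent (k = 19.0 M⁻¹ h⁻¹)

Monday's keeps 43 % of its left-handed substrate and 98 % of its right-handed substrate. From that left-handed remainder, s gives an excess of 94.1 %. A neighbouring flask, the same as Monday's but with 0.84 M of partner, keeps 1.2 % of its left-handed substrate, for which s gives 83.6 %, and that flask ends at 81.6 %.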